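The synthesis rests on cutting the C9–O9 bond. This bond joins ring A to the oxygen of the five-membered ring (O9–C9–C11–C12–C13) at the foot of the orthoester cage. C9 is γ to C13 and O9 lies equatorial on ring A, so O9 can take the place of an equatorial tertiary H-9. One carboxylate-directed, manganese-catalysed C–H lactonisation forms this bond, closes the γ-lactone and fixes C9 with retention. Its precursor is the complete ring A (7β-acetate, 8β-methyl, C5 hydroxyisopropyl, C10 spiro δ-lactone) with an axial propanoic acid chain on C9. Ring A is built by annulation and conjugate addition, and the cage is grown from C12 afterwards.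

Key step: step 13

Atom labels: ring A is C5 (bears C4, the CMe2–O carbon), C6 (CH2), C7 (O), C8 (CH3), C9, C10 (quaternary). C1–C2–C3 is the CH2CH2C(=O) arm on C10 and C19 is its OCH2 carbon. C11–C12–C13 is the chain on C9 (C13 is the carboxyl carbon). C1' (CH–CH3), C2' (bears the carboxyl), C3' (carbinol) and C4' (ketal carbon) are the cage carbons. β is the face of ring A that carries C4, O7, the C8 methyl group and C19; α is the opposite face.

Design remark: the O7 acetate and the free tertiary alcohol suit the oxidation, because the acyloxy group deactivates H-7, which is syn-axial to the acid chain. They do not suit enolate chemistry. Step 14 therefore removes the acetate and opens the equally enolisable δ-lactone in one operation directly after the key step, and step 20 restores the δ-lactone.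

Assumption: 28 is used as the E/Z mixture that the condensation delivers, since alkylidene β-keto esters interconvert readily and the carbon between the two carbonyl groups of the adduct is labile anyway.

Step 1
Reactants: 1 ethyl (E)-4-oxobut-2-enoate; 2 methyl 3-oxobutanoate
Product: 4 cyclohexenone diester (C9 ketone; C7=C8; 5β-CO2Et; CO2Me on labile C10), via Michael adduct 3 (not isolated)
Conditions: (S)-α,α-diphenylprolinol trimethylsilyl ether (10 mol %), PhCO2H (10 mol %), toluene, 0 °C → rt; then p-TsOH·H2O (20 mol %), toluene, 80 °C
Reagents that add atoms: none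
Why: Iminium-catalysed asymmetric Michael addition followed by acid-promoted intramolecular aldol condensation: the silyloxydiphenylmethyl group of the (S)-amine shields one face of the enal iminium ion, so the keto ester carbon bonds to the open face and sets C5, and the acetyl methyl group then condenses with the aldehyde to give the C7=C8 enone.

Step 2
Reactants: 4 cyclohexenone diester
Product: 6 cis-fused keto γ-lactone (C19(=O)–O–C4Me2 bridge on the β face of C10 and C5), via tertiary alcohol 5 (not isolated)
Conditions: MeMgBr (4 equiv), LaCl3·2LiCl (30 mol %), THF, −78 → 0 °C; aq NH4Cl; then p-TsOH·H2O (5 mol %), toluene, 90 °C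
Reagents that add atoms: methylmagnesium bromide, C[Mg]Br
Why: Grignard addition to an ester: the first equivalent turns the β-keto ester into its magnesium enolate, which masks ketone, enone and methyl ester, so two methyl groups add only to the ethyl ester, and the tertiary alcohol 5 then closes the five-membered lactone by transesterification of the β-keto ester, which is possible only for the cis ring fusion that the labile C10 can adopt.

Step 3
Reactants: 6 cis-fused keto γ-lactone; 7 tert-butyl acrylate
Product: 8 quaternary keto lactone (10α-CH2CH2CO2t-Bu; C19 β)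
Conditions: DBU (10 mol %), MeCN, rt
Reagents that add atoms: none
Why: Base-catalysed Michael addition of a β-keto lactone: the planar C10 enolate is attacked on the face that carries H-5, because only this keeps the five-membered lactone cis-fused, so the new arm ends up α and C19 β on the quaternary C10.

Step 4
Reactants: 8 quaternary keto lactone
Product: 9 tosylhydrazone of 8
Conditions: TsNHNH2 (1.2 equiv), AcOH (cat.), EtOH, 60 °C
Reagents that add atoms: 4-methylbenzenesulfonohydrazide, Cc1ccc(cc1)S(=O)(=O)NN
Why: Acid-catalysed hydrazone formation; the weakly nucleophilic sulfonyl hydrazide condenses with the ketone and leaves the tert-butyl ester and the hindered lactone alone.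

Step 5
Reactants: 9 tosylhydrazone
Product: 11 C8=C9 cyclohexene lactone, via allylic diazene 10 (not isolated)
Conditions: catecholborane (2.5 equiv), CHCl3, −10 °C; then NaOAc·3H2O, reflux
Reagents that add atoms: none
Why: Reduction of an α,β-unsaturated tosylhydrazone with alkene transposition: hydride adds to C9, sulfinate is lost, and the allylic diazene 10 expels N2 in a retro-ene step that delivers hydrogen to C7 and moves the double bond to C8=C9.

Step 6
Reactants: 11 C8=C9 cyclohexene lactone
Product: 12 C7 enone (C8=C9; C10 quaternary)
Conditions: Rh2(C6H10NO)4 (dirhodium tetracaprolactamate, 1 mol %), t-BuOOH (70% aq, 5 equiv), K2CO3, CH2Cl2, rt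
Reagents that add atoms: tert-butyl hydroperoxide, CC(C)(C)OO
Why: Rhodium-catalysed allylic C–H oxidation with t-BuOOH: C7 is the only allylic CH2 because the other allylic position is the quaternary C10, so the peroxy radical couples at the unhindered end of the allyl radical and the C7 enone results.

Step 7
Reactants: 12 C7 enone; 13 but-3-enylmagnesium bromide
Product: 15 ketone bearing 9α-but-3-enyl and 8β-methyl groups, via magnesium enolate 14 (not isolated)
Conditions: CuBr·SMe2 (20 mol %), THF, −78 °C; then MeI (5 equiv), HMPA, −78 → −20 °C
Reagents that add atoms: iodomethane, CI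
Why: Copper-catalysed conjugate addition with enolate alkylation (vicinal difunctionalisation of an enone): the organocopper reagent attacks C9 axially, trans to the C5 substituent and anti to the pseudoaxial C19 on C10, which places the chain α and H-9 β, and iodomethane then enters anti to the new chain on an axial path to give the trans 8β-methyl group.

Step 8
Reactants: 15 ketone
Product: 16 7β-alcohol
Conditions: LiBH(s-Bu)3 (1.2 equiv), THF, −78 °C
Reagents that add atoms: none
Why: Bulky trialkylborohydride reduction of a cyclohexanone by equatorial attack: in the conformer with the C8 methyl group and the C9 chain equatorial the β face is screened by the axial C4, so hydride comes from the α face and gives the 7β-alcohol cis to the methyl group, as in the cis-selective reduction of 2-methylcyclohexanone.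

Step 9
Reactants: 16 7β-alcohol
Product: 17 tetraol (C3 and C19 primary; C7 secondary; C4 tertiary)
Conditions: LiAlH4 (excess), THF, 0 °C → reflux
Reagents that add atoms: none
Why: Exhaustive LiAlH4 reduction opens the fused lactone to the C19 primary and C4 tertiary alcohols and converts the tert-butyl ester into the C3 primary alcohol without touching any stereocentre or the terminal alkene.

Step 10
Reactants: 17 tetraol
Product: 19 spiro δ-lactone diol, via lactol 18 (not isolated)
Conditions: TEMPO (20 mol %), PhI(OAc)2 (2.5 equiv), CH2Cl2, rt
Reagents that add atoms: none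
Why: Oxoammonium-mediated oxidative lactonisation of a 1,5-diol: the unhindered C3 alcohol is oxidised first, the aldehyde is trapped by the neopentyl C19 hydroxyl as the six-membered lactol 18, and this is oxidised on to the lactone while the secondary and tertiary alcohols are left.

Step 11
Reactants: 19 spiro δ-lactone diol
Product: 20 7β-acetate
Conditions: Ac2O (1.5 equiv), pyridine, DMAP (cat.), CH2Cl2, 0 °C → rt
Reagents that add atoms: acetic anhydride, CC(=O)OC(C)=O
Why: Acylation under nucleophilic catalysis is selective for the secondary 7β-alcohol over the tertiary alcohol, and the acetate installed here lowers the reactivity of H-7 in step 13.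

Step 12
Reactants: 20 7β-acetate
Product: 21 ring A propanoic acid (axial 9α chain; equatorial H-9β)
Conditions: RuCl3·xH2O (3 mol %), NaIO4 (4.1 equiv), EtOAc/MeCN/H2O, 0 °C → rt
Reagents that add atoms: sodium periodate NaIO4, [Na+].[O-]I(=O)(=O)=O; water, O
Why: RuO4-catalysed oxidative cleavage of a terminal alkene to the carboxylic acid with loss of one carbon, which unveils the directing group one step before it is used and leaves acetate, lactone and tertiary alcohol untouched.

Step 13
Reactants: 21 ring A propanoic acid
Product: 22 spiro γ-lactone on ring A (O9 β and equatorial)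
Conditions: [Mn(CF3SO3)2((S,S)-pdp)] (pdp = N,N'-bis(2-pyridylmethyl)-2,2'-bipyrrolidine; 3 × 1 mol %), 30% aq H2O2 (3 × 0.7 equiv, syringe pump), (CF3)2CHOH, 0 °C (antipodal ligand to be compared)
Reagents that add atoms: none
Why: The acid displaces a triflate on divalent manganese, the bound acid helps to cleave H2O2 heterolytically to a high-valent manganese oxo carboxylate, and this oxo abstracts H-9 through a cyclic array of seven heavy atoms (O=Mn–O–C13–C12–C11–C9), H-9 being the only hydrogen that sits γ to the carboxyl group. The short-lived C9 radical is captured by the metal-bound carboxylate oxygen before it can invert, which forms the C9–O9 bond and closes the five-membered ring O9–C9–C11–C12–C13 (five-membered closure by exo-type attack of the tethered oxygen on C9). The closest known reaction type is the carboxylic-acid-directed γ-C(sp3)–H lactonisation of alkanoic acids with H2O2 and manganese or iron complexes of bis(pyridylmethyl)bipyrrolidine ligands, which is established for tertiary methines and runs with retention. The one new stereocentre, C9, is under substrate control: oxygen takes the equatorial β position that H-9 held, a position fixed in step 7 by the axial entry of the chain. Site selectivity is needed against H-8, H-5 and H-7: H-8 is δ to the acid and adjacent to the acetoxy carbon, H-5 is adjacent to the carbinol carbon whose hydroxyl group is hydrogen-bonded to the fluorinated solvent, H-7 is deactivated by the acetate, and the lactone CH2 groups are electron-poor. Because the neighbouring quaternary C10 crowds the methine, the unsubstituted small ligand, portionwise catalyst and slow peroxide addition are chosen.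

Step 14
Reactants: 22 spiro γ-lactone
Product: 23 triol pyrrolidine amide (γ-lactone intact)
Conditions: pyrrolidine (10 equiv), 1,5,7-triazabicyclo[4.4.0]dec-5-ene (20 mol %), THF, 50 °C
Reagents that add atoms: pyrrolidine, C1CCNC1
Why: Base-catalysed aminolysis of esters: the strained δ-lactone and the acetate are cleaved by pyrrolidine, whereas opening of the γ-lactone would give a tertiary γ-hydroxy amide that recloses, so the only carbonyl group left with readily removable α-hydrogens is the γ-lactone.

Step 15
Reactants: 23 triol pyrrolidine amide
Product: 24 tris(triethylsilyl) ether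
Conditions: Et3SiOSO2CF3 (4 equiv), 2,6-lutidine, CH2Cl2, −78 → 0 °C
Reagents that add atoms: triethylsilyl trifluoromethanesulfonate, CC[Si](CC)(CC)OS(=O)(=O)C(F)(F)F
Why: Silyl triflate silylation covers primary, secondary and tertiary hydroxyl groups alike, so no acidic proton or nucleophilic alkoxide is left for the enolate steps.

Step 16
Reactants: 24 tris(triethylsilyl) ether
Product: 25 α-methyl γ-lactone
Conditions: LiN(SiMe3)2 (1.1 equiv), THF, −78 °C; MeI (3 equiv)
Reagents that add atoms: iodomethane, CI
Why: Lactone enolate alkylation: LiN(SiMe3)2 is basic enough for the lactone but not for the much less acidic tertiary amide, and iodomethane enters from the lactone face next to C8, away from the quaternary C10 (this centre is planarised again in step 18).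

Step 17
Reactants: 26 methyl 4,4-dimethoxy-3-oxopentanoate; 27 acetaldehyde
Product: 28 methyl 2-ethylidene-4,4-dimethoxy-3-oxopentanoate
Conditions: piperidine (10 mol %), AcOH (10 mol %), 4 Å MS, CH2Cl2, 0 °C
Reagents that add atoms: none
Why: Knoevenagel condensation of an active methylene compound with an aldehyde under amine/acid catalysis.

Step 18
Reactants: 25 α-methyl γ-lactone; 28 methyl 2-ethylidene-4,4-dimethoxy-3-oxopentanoate
Product: 29 Michael adduct β-keto ester (C12 quaternary)
Conditions: LiN(SiMe3)2 (1.1 equiv), THF, −78 °C; then 28 (1.5 equiv), −78 °C; AcOH quench at −78 °C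
Reagents that add atoms: none
Why: Michael addition of a tetrasubstituted lithium lactone enolate to a doubly activated alkylidene β-keto ester: the acceptor approaches the enolate face that looks toward C8 and not the one blocked by the quaternary C10, which sets C12 with its methyl group on the C10 side, and a lithium-bridged synclinal arrangement that keeps the acceptor methyl group outside the lactone ring is expected to set C1'.

Step 19
Reactants: 29 Michael adduct β-keto ester
Product: 30 β-hydroxy ester
Conditions: CeCl3 (1.5 equiv), LiBHEt3 (1.1 equiv), THF, −78 °C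
Reagents that add atoms: none
Why: Lewis-acid-mediated hydride reduction of an α-substituted β-keto ester through an open, non-chelated transition state with the ester group perpendicular to the carbonyl gives the 2,3-anti hydroxy ester at C3', while the labile C2' is expected to sit as the less congested epimer with the ester anti to the C1' methyl group, and at −78 °C the ketone reacts well ahead of ester, lactone and amide.

Step 20
Reactants: 30 β-hydroxy ester
Product: 32 chermebilaene B, via deprotected keto ester 31 (not isolated)
Conditions: 2 M HCl, THF, 40 °C; then p-TsOH·H2O (10 mol %), 4 Å MS, benzene, 50 °C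
Reagents that add atoms: water, O
Why: Acid-catalysed deprotection and acetalisation cascade: the silyl ethers and the dimethyl ketal fall, the freed C19 hydroxyl displaces pyrrolidine to restore the δ-lactone, the C4' ketone is captured by the C2' ester as a five-membered acyloxy lactol, and its remaining hydroxyl together with the C3' hydroxyl adds to C13 with loss of water to give the orthoester, C4' and C13 being formed reversibly in the only geometry that the cis-fused cage allows.

Compound list
1 | ethyl (E)-4-oxobut-2-enoate | CCOC(=O)/C=C/C=O | starting material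
2 | methyl 3-oxobutanoate | COC(=O)CC(C)=O | starting material
3 | 4-ethyl 1-methyl (3R)-2-acetyl-3-(2-oxoethyl)butanedioate (C2 labile) | O=CC[C@@H](C(=O)OCC)C(C(C)=O)C(=O)OC | intermediate
4 | cyclohexenone diester: C9 ketone, C7=C8, 5β-CO2Et, CO2Me on labile C10 | C1=CC[C@@H](C(=O)OCC)C(C(=O)OC)C1=O | intermediate
5 | tertiary alcohol: 5β-C(CH3)2OH, CO2Me on labile C10 | C1=CC[C@@H](C(C)(C)O)C(C(=O)OC)C1=O | intermediate
6 | cis-fused keto γ-lactone: C19(=O)–O–C4Me2 on the β face, H-5 and H-10 α | C1=CC[C@@H]2[C@H](C1=O)C(=O)OC2(C)C | intermediate
7 | tert-butyl acrylate | C=CC(=O)OC(C)(C)C | starting material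
8 | quaternary keto lactone: 10α-CH2CH2CO2t-Bu, C19 β | C1=CC[C@@H]2[C@](CCC(=O)OC(C)(C)C)(C1=O)C(=O)OC2(C)C | intermediate
9 | tosylhydrazone of 8 at C9 | C1=CC[C@@H]2[C@](CCC(=O)OC(C)(C)C)(C1=NNS(=O)(=O)c1ccc(C)cc1)C(=O)OC2(C)C | intermediate
10 | allylic diazene at C9 (configuration at C9 without consequence) | C1=CC[C@@H]2[C@](CCC(=O)OC(C)(C)C)(C1N=N)C(=O)OC2(C)C | intermediate
11 | C8=C9 cyclohexene lactone, C7 is CH2 | C=1CC[C@@H]2[C@](CCC(=O)OC(C)(C)C)(C=1)C(=O)OC2(C)C | intermediate
12 | C7 enone with C8=C9 | C=1C(=O)C[C@@H]2[C@](CCC(=O)OC(C)(C)C)(C=1)C(=O)OC2(C)C | intermediate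
13 | but-3-enylmagnesium bromide | C=CCC[Mg]Br | starting material
14 | bromomagnesium C7 enolate with 9α-but-3-enyl group | C1=C(O[Mg]Br)C[C@@H]2[C@](CCC(=O)OC(C)(C)C)([C@@H]1CCC=C)C(=O)OC2(C)C | intermediate
15 | C7 ketone with 8β-methyl and 9α-but-3-enyl groups | C[C@H]1C(=O)C[C@@H]2[C@](CCC(=O)OC(C)(C)C)([C@@H]1CCC=C)C(=O)OC2(C)C | intermediate
16 | 7β-alcohol | C[C@H]1[C@@H](O)C[C@@H]2[C@](CCC(=O)OC(C)(C)C)([C@@H]1CCC=C)C(=O)OC2(C)C | intermediate
17 | tetraol: 7β-OH, 5β-C(CH3)2OH, 10β-CH2OH, 10α-(CH2)3OH | C[C@H]1[C@@H](O)C[C@@H](C(C)(C)O)[C@@](CCCO)(CO)[C@@H]1CCC=C | intermediate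
18 | spiro lactol (C3 hemiacetal) | C[C@H]1[C@@H](O)C[C@@H](C(C)(C)O)[C@]2(CCC(O)OC2)[C@@H]1CCC=C | intermediate
19 | spiro δ-lactone diol | C[C@H]1[C@@H](O)C[C@@H](C(C)(C)O)[C@]2(CCC(=O)OC2)[C@@H]1CCC=C | intermediate
20 | 7β-acetate with 9α-but-3-enyl chain | C[C@H]1[C@@H](OC(C)=O)C[C@@H](C(C)(C)O)[C@]2(CCC(=O)OC2)[C@@H]1CCC=C | intermediate
21 | ring A propanoic acid with equatorial tertiary H-9β (key-step precursor) | C[C@H]1[C@@H](OC(C)=O)C[C@@H](C(C)(C)O)[C@]2(CCC(=O)OC2)[C@@H]1CCC(=O)O | intermediate
22 | spiro γ-lactone on ring A, O9 β (key-step product) | C[C@H]1[C@@H](OC(C)=O)C[C@@H](C(C)(C)O)[C@]2(CCC(=O)OC2)[C@]12CCC(=O)O2 | intermediate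
23 | triol pyrrolidine amide with intact spiro γ-lactone | C[C@H]1[C@@H](O)C[C@@H](C(C)(C)O)[C@@](CCC(=O)N2CCCC2)(CO)[C@]13CCC(=O)O3 | intermediate
24 | tris(triethylsilyl) ether of 23 | C[C@H]1[C@@H](O[Si](CC)(CC)CC)C[C@@H](C(C)(C)O[Si](CC)(CC)CC)[C@@](CCC(=O)N2CCCC2)(CO[Si](CC)(CC)CC)[C@]13CCC(=O)O3 | intermediate
25 | α-methyl γ-lactone (C12 methyl on the C8 side) | C[C@H]1[C@@H](O[Si](CC)(CC)CC)C[C@@H](C(C)(C)O[Si](CC)(CC)CC)[C@@](CCC(=O)N2CCCC2)(CO[Si](CC)(CC)CC)[C@]13C[C@H](C)C(=O)O3 | intermediate
26 | methyl 4,4-dimethoxy-3-oxopentanoate | COC(=O)CC(=O)C(C)(OC)OC | starting material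
27 | acetaldehyde | CC=O | starting material
28 | methyl 2-ethylidene-4,4-dimethoxy-3-oxopentanoate (E/Z mixture) | CC=C(C(=O)OC)C(=O)C(C)(OC)OC | intermediate
29 | Michael adduct β-keto ester: C12 quaternary, C1' set, C2' labile (drawn as needed) | C[C@H]1[C@@H](O[Si](CC)(CC)CC)C[C@@H](C(C)(C)O[Si](CC)(CC)CC)[C@@](CCC(=O)N2CCCC2)(CO[Si](CC)(CC)CC)[C@]13C[C@](C)([C@@H](C)[C@@H](C(=O)OC)C(=O)C(C)(OC)OC)C(=O)O3 | intermediate
30 | β-hydroxy ester (C2'/C3' anti) | C[C@H]1[C@@H](O[Si](CC)(CC)CC)C[C@@H](C(C)(C)O[Si](CC)(CC)CC)[C@@](CCC(=O)N2CCCC2)(CO[Si](CC)(CC)CC)[C@]13C[C@](C)([C@@H](C)[C@@H](C(=O)OC)[C@H](O)C(C)(OC)OC)C(=O)O3 | intermediate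
31 | deprotected hydroxy keto ester with restored δ-lactone | C[C@H]1[C@@H](O)C[C@@H](C(C)(C)O)[C@]2(CCC(=O)OC2)[C@]13C[C@](C)([C@@H](C)[C@@H](C(=O)OC)[C@H](O)C(C)=O)C(=O)O3 | intermediate
32 | chermebilaene B | C[C@H]1[C@@H](O)C[C@@H](C(C)(C)O)[C@]2(CCC(=O)OC2)[C@]12C[C@]1(C)[C@@H](C)[C@H]3C(=O)O[C@@]4(C)O[C@@]1(O[C@@H]34)O2 | target

Total step count: 20.
Longest linear sequence: 19 (steps 1–16 and 18–20; step 17 is a one-step side branch).

Steps most likely to fail

Step 13. Hydrogen abstraction at the methine next to the quaternary C10 may be too slow. Catalyst decay, attack at H-8 or oxidative loss of CO2 could then take over. The fallback brings the oxygen in without a tether and sets out from 21. Compound 21 is treated with methyl(trifluoromethyl)dioxirane (CH2Cl2/1,1,1-trifluoroacetone, −20 °C). This electrophilic reagent inserts oxygen into the most electron-rich and least shielded tertiary C–H bond in a concerted step with retention. H-9 is the only methine hydrogen that is both equatorial and remote from an oxygen substituent. The resulting 9β-hydroxy acid F1 lactonises on mildly acidic work-up, and the route is rejoined at 22.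

Step 18. Three processes threaten this step:
- proton transfer from the γ-methyl group of the acceptor to the basic enolate
- reversal of the addition
- weak control of the configuration at C1'

The fallback removes the base and sets out from 25. Compound 25 is converted with LiN(SiMe3)2 and Me3SiCl into the trimethylsilyl ketene acetal F2. F2 is then combined with 28 in a Mukaiyama–Michael addition under two-point activation of the keto ester by Sc(CF3SO3)3 (10 mol %, CH2Cl2, −78 °C). Aqueous work-up cleaves the silyl enol ether that is formed first, and the route is rejoined at 29.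

Step 19. Hydride may be delivered to both faces of the ketone, both epimers at the labile C2' may be reduced, and the lactone may be attacked. The fallback makes C2' and C3' in one C–C bond formation instead of a reduction and sets out from 25. The lithium enolate of 25 is added to methyl (E)-but-2-enoate to give the crotonate adduct F3. F3 has no enolisable lactone any more. Its ester enolate (LiN(i-Pr)2, THF, −78 °C) is then joined to 2,2-dimethoxypropanal in an anti-selective aldol addition through a closed chair-like transition state, on the enolate face opposite the bulky C12 substituent. This bypasses 28 and 29, and the route is rejoined at 30.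

Further compounds
F1 | step 13 | 9β-hydroxy acid | C[C@H]1[C@@H](OC(C)=O)C[C@@H](C(C)(C)O)[C@]2(CCC(=O)OC2)[C@]1(O)CCC(=O)O
F2 | step 18 | trimethylsilyl ketene acetal of 25 | C[C@H]1[C@@H](O[Si](CC)(CC)CC)C[C@@H](C(C)(C)O[Si](CC)(CC)CC)[C@@](CCC(=O)N2CCCC2)(CO[Si](CC)(CC)CC)[C@]13CC(C)=C(O[Si](C)(C)C)O3
F3 | step 19 | crotonate adduct (methyl ester, C12 and C1' set) | C[C@H]1[C@@H](O[Si](CC)(CC)CC)C[C@@H](C(C)(C)O[Si](CC)(CC)CC)[C@@](CCC(=O)N2CCCC2)(CO[Si](CC)(CC)CC)[C@]13C[C@](C)([C@@H](C)CC(=O)OC)C(=O)O3
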